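**Retrosynthetic overview**
1. The strategy rests on ring B: its C2'(OH)–C3'(prenyl)–C4'(OH)–C5'(OMe) arc, with the C2' and C5' oxygens para to each other, maps onto the four ring carbons of a squarate. The remaining C6'–C1' pair is a vinyl group on chromone C3, C1' being the former formyl carbon.
2. Ring B is disconnected to a 4-methoxy-4-(chromonylvinyl)cyclobutenone by thermal 4π-opening and 6π-closure (C1'–C2' bond). The cyclobutenone comes from an (E)-iodovinylchromone-derived alkenylmagnesium and 3-allyl-4-isopropoxycyclobutenedione (C5'–C6' bond).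
3. The iodovinylchromone comes from a 3-formylchromone (Takai olefination), itself from 2,4-dihydroxyacetophenone (Vilsmeier–Haack); the dione comes from diisopropyl squarate and allylmagnesium bromide.
4. Ring order: ring A is bought, ring C is closed at O1–C2, the squarate four-membered ring is attached, and ring B is formed last by ring expansion. Both isopropyl ethers are then removed with BCl3 and the allyl group is turned into prenyl by cross-metathesis as the final, acid-free step.

Key step: step 8

Remark: the target has no stereocentre, so the cyclobutenone carbinols are carried as racemates; allyl is used as a prenyl surrogate until after the only acidic deprotection.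

**Step 1**
Reactants: 1 diisopropyl squarate; 2 allylmagnesium bromide
Product: 3 4-allyl-4-hydroxy-2,3-diisopropoxycyclobut-2-en-1-one (racemic)
Conditions: THF, −78 °C; then sat. aq NH4Cl
Reagents that add atoms: none
Why: Grignard 1,2-addition to one carbonyl of the squarate stops at the tertiary alkoxide at low temperature; allyl is chosen because prenylmagnesium halides bond through their tertiary end, and the racemic carbinol centre is erased in step 2.

**Step 2**
Reactants: 3 4-allyl-4-hydroxy-2,3-diisopropoxycyclobut-2-en-1-one
Product: 4 3-allyl-4-isopropoxycyclobut-3-ene-1,2-dione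
Conditions: conc. HCl (cat.), CH2Cl2, rt
Reagents that add atoms: none
Why: Acid-induced ionisation of the carbinol to an alkoxy-stabilised cyclobutenyl cation and collapse of the resulting hemiketal should give the 3-alkyl-4-alkoxycyclobutenedione with net loss of propan-2-ol (the standard squarate adduct hydrolysis).

**Step 3**
Reactants: 5 2,4-dihydroxyacetophenone
Product: 6 2-hydroxy-4-isopropoxyacetophenone
Conditions: 2-bromopropane, K2CO3, DMF, 60 °C
Reagents that add atoms: 2-bromopropane CC(C)Br
Why: Williamson etherification is selective for the 4-hydroxyl because the 2-hydroxyl is held in a hydrogen bond to the acetyl carbonyl and is much less nucleophilic.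

**Step 4**
Reactants: 6 2-hydroxy-4-isopropoxyacetophenone
Product: 7 7-isopropoxy-4-oxo-4H-chromene-3-carbaldehyde (7-isopropoxy-3-formylchromone)
Conditions: POCl3, DMF, 0 °C → 50 °C; then ice–water
Reagents that add atoms: N,N-dimethylformamide CN(C)C=O; water O
Why: Vilsmeier–Haack reaction: the methyl ketone is formylated twice by the chloroiminium reagent, the phenol oxygen closes ring C at O1–C2 with loss of dimethylamine, and hydrolysis of the remaining iminium releases the 3-formyl group.

**Step 5**
Reactants: 7 7-isopropoxy-3-formylchromone; 8 iodoform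
Product: 9 (E)-3-(2-iodovinyl)-7-isopropoxy-4H-chromen-4-one
Conditions: CrCl2 (6 equiv), THF–1,4-dioxane, 0 °C → rt
Reagents that add atoms: none
Why: Takai olefination: the geminal dichromium carbenoid from CHI3 and CrCl2 adds to the aldehyde and eliminates to the (E)-iodoalkene, while the vinylogous-ester carbonyl of the chromone is far less reactive than the aldehyde.

**Step 6**
Reactants: 9 (E)-3-(2-iodovinyl)-7-isopropoxy-4H-chromen-4-one; 4 3-allyl-4-isopropoxycyclobut-3-ene-1,2-dione
Product: 11 2-allyl-4-hydroxy-3-isopropoxy-4-[(E)-2-(7-isopropoxy-4-oxo-4H-chromen-3-yl)vinyl]cyclobut-2-en-1-one (racemic), via alkenylmagnesium chloride 10 (not isolated)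
Conditions: iPrMgCl·LiCl (1.0 equiv), THF, −40 °C; then 4, −78 °C; sat. aq NH4Cl
Reagents that add atoms: none
Why: Iodine–magnesium exchange on the alkenyl iodide proceeds with retention of the E geometry at a temperature the chromone tolerates, and the alkenyl Grignard then adds 1,2 to the ketone-like carbonyl of 4 next to the isopropoxy carbon (the other carbonyl is a deactivated vinylogous ester), which fixes the substitution pattern of ring B; the new carbinol centre is racemic and later becomes aromatic C5'.

**Step 7**
Reactants: 11 2-allyl-4-hydroxy-3-isopropoxy-4-[(E)-2-(7-isopropoxy-4-oxo-4H-chromen-3-yl)vinyl]cyclobut-2-en-1-one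
Product: 12 2-allyl-3-isopropoxy-4-methoxy-4-[(E)-2-(7-isopropoxy-4-oxo-4H-chromen-3-yl)vinyl]cyclobut-2-en-1-one (racemic)
Conditions: MeI, Ag2O, MeCN, rt, dark
Reagents that add atoms: iodomethane CI
Why: Silver-oxide-promoted O-methylation (Purdie conditions) caps the tertiary alcohol under near-neutral conditions that spare the cyclobutenone and the chromone; this oxygen becomes the 5'-methoxy group.

**Step 8**
Reactants: 12 2-allyl-3-isopropoxy-4-methoxy-4-[(E)-2-(7-isopropoxy-4-oxo-4H-chromen-3-yl)vinyl]cyclobut-2-en-1-one
Product: 15 3'-allyl-2'-hydroxy-4',7-diisopropoxy-5'-methoxyisoflavone, via dienylketene 13 (not isolated), via cyclohexa-2,4-dienone 14 (not isolated)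
Conditions: p-xylene, reflux (138 °C), Ar
Reagents that add atoms: none
Why: Heating opens the C1–C4 bond of the cyclobutenone by conrotatory 4π-electrocyclic ring opening to dienylketene 13, whose ketene carbon then bonds to the terminal vinyl carbon (the former formyl carbon) in a 6π-electrocyclisation that forms the C1'–C2' bond and closes six-membered ring B as cyclohexa-2,4-dienone 14, which enolises to phenol 15. The closest known reaction is the Moore-type thermal rearrangement of squarate-derived 4-alkenyl-4-alkoxycyclobutenones to hydroquinone monoethers. Ring B is therefore closed by 6π-electrocyclic carbon–carbon bond formation directly on chromone C3, with no coupling at that carbon. No stereocentre remains, since the racemic carbinol carbon becomes aromatic C5' and the sp3 carbon of 14 is lost on tautomerisation. The step needs inward rotation of the alkenyl arm, which the strong outward preference of the C4 methoxy donor secures (a ketene with the arm outside can only revert to 12), and the E alkene keeps the chromonyl group away from the ketene during closure. Regiochemistry is fixed by connectivity: the ketene oxygen emerges as the free 2'-hydroxyl, the methylated carbinol oxygen as the 5'-methoxy, the squarate alkoxy as O4' and the allyl-bearing carbon as C3'.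

**Step 9**
Reactants: 15 3'-allyl-2'-hydroxy-4',7-diisopropoxy-5'-methoxyisoflavone
Product: 16 3'-allyl-2',4',7-trihydroxy-5'-methoxyisoflavone
Conditions: BCl3 (1 M in CH2Cl2, 4 equiv), CH2Cl2, −78 → 0 °C; then H2O
Reagents that add atoms: none
Why: Lewis-acid dealkylation with BCl3 removes secondary isopropyl groups from aryl ethers much faster than a methyl group at low temperature, and the terminal allyl group, unlike prenyl, should not cyclise onto the flanking phenols under these cold conditions.

**Step 10**
Reactants: 16 3'-allyl-2',4',7-trihydroxy-5'-methoxyisoflavone; 17 2-methyl-2-butene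
Product: 18 Piscisoflavone A
Conditions: second-generation Grubbs catalyst (H2IMes)(PCy3)Cl2Ru=CHPh (5 mol %), 2-methyl-2-butene–CH2Cl2, 40 °C, sealed tube
Reagents that add atoms: none
Why: Olefin cross-metathesis of the terminal allyl group with a large excess of 2-methyl-2-butene exchanges the CH2 terminus for CMe2 with release of propene; the ruthenium carbene tolerates free phenols and the neutral conditions prevent chroman formation between the prenyl group and the neighbouring hydroxyls.

**Compound list**
1 | diisopropyl squarate | CC(C)OC1=C(OC(C)C)C(=O)C1=O | starting material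
2 | allylmagnesium bromide | C=CC[Mg]Br | starting material
3 | 4-allyl-4-hydroxy-2,3-diisopropoxycyclobut-2-en-1-one (racemic) | C=CCC1(O)C(OC(C)C)=C(OC(C)C)C1=O | intermediate
4 | 3-allyl-4-isopropoxycyclobut-3-ene-1,2-dione | C=CCC1=C(OC(C)C)C(=O)C1=O | intermediate
5 | 2,4-dihydroxyacetophenone | CC(=O)c1ccc(O)cc1O | starting material
6 | 2-hydroxy-4-isopropoxyacetophenone | CC(=O)c1ccc(OC(C)C)cc1O | intermediate
7 | 7-isopropoxy-4-oxo-4H-chromene-3-carbaldehyde | O=Cc1coc2cc(OC(C)C)ccc2c1=O | intermediate
8 | iodoform | IC(I)I | starting material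
9 | (E)-3-(2-iodovinyl)-7-isopropoxy-4H-chromen-4-one | I/C=C/c1coc2cc(OC(C)C)ccc2c1=O | intermediate
10 | [(E)-2-(7-isopropoxy-4-oxo-4H-chromen-3-yl)vinyl]magnesium chloride (LiCl complex, not isolated) | Cl[Mg]/C=C/c1coc2cc(OC(C)C)ccc2c1=O | intermediate
11 | 2-allyl-4-hydroxy-3-isopropoxy-4-[(E)-2-(7-isopropoxy-4-oxo-4H-chromen-3-yl)vinyl]cyclobut-2-en-1-one (racemic) | C=CCC1=C(OC(C)C)C(O)(/C=C/c2coc3cc(OC(C)C)ccc3c2=O)C1=O | intermediate
12 | 2-allyl-3-isopropoxy-4-methoxy-4-[(E)-2-(7-isopropoxy-4-oxo-4H-chromen-3-yl)vinyl]cyclobut-2-en-1-one (racemic) | C=CCC1=C(OC(C)C)C(OC)(/C=C/c2coc3cc(OC(C)C)ccc3c2=O)C1=O | intermediate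
13 | (3Z,5E)-2-allyl-3-isopropoxy-4-methoxy-6-(7-isopropoxy-4-oxo-4H-chromen-3-yl)hexa-1,3,5-trien-1-one (dienylketene, not isolated) | O=C=C(CC=C)/C(OC(C)C)=C(OC)\C=C\c1coc2cc(OC(C)C)ccc2c1=O | intermediate
14 | 2-allyl-3-isopropoxy-4-methoxy-6-(7-isopropoxy-4-oxo-4H-chromen-3-yl)cyclohexa-2,4-dien-1-one (racemic, not isolated) | O=C1C(CC=C)=C(OC(C)C)C(OC)=CC1c1coc2cc(OC(C)C)ccc2c1=O | intermediate
15 | 3'-allyl-2'-hydroxy-4',7-diisopropoxy-5'-methoxyisoflavone | COc1cc(-c2coc3cc(OC(C)C)ccc3c2=O)c(O)c(CC=C)c1OC(C)C | intermediate
16 | 3'-allyl-2',4',7-trihydroxy-5'-methoxyisoflavone | COc1cc(-c2coc3cc(O)ccc3c2=O)c(O)c(CC=C)c1O | intermediate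
17 | 2-methyl-2-butene | CC=C(C)C | starting material
18 | Piscisoflavone A | COc1cc(-c2coc3cc(O)ccc3c2=O)c(O)c(CC=C(C)C)c1O | target

**Total step count:** 10
**Longest linear sequence:** 8 steps (5 → 6 → 7 → 9 → 11 → 12 → 15 → 16 → 18; the squarate branch 1 → 3 → 4 joins at step 6)

**Steps most likely to fail**

Step 6. The iodine–magnesium exchange on the unactivated alkenyl iodide may be slow enough at −40 °C that isopropyl- or alkenylmagnesium attacks C2 or C4 of the pyranone; the alkenylmagnesium may also deprotonate the activated allylic CH2 of 4 instead of adding to its carbonyl. The fallback keeps every reactive organometallic away from the chromone and sets out from dione 4 and acetophenone 6. (E)-1,2-Bis(tributylstannyl)ethene is treated with n-BuLi in THF at −78 °C to give (E)-2-(tributylstannyl)vinyllithium F1, which is added to 4 at −78 °C to give 2-allyl-4-hydroxy-3-isopropoxy-4-[(E)-2-(tributylstannyl)vinyl]cyclobut-2-en-1-one F2. Separately, 6 is condensed with DMF dimethyl acetal to (E)-3-(dimethylamino)-1-(2-hydroxy-4-isopropoxyphenyl)prop-2-en-1-one F3, which iodine cyclises to 3-iodo-7-isopropoxy-4H-chromen-4-one F4. Stille coupling of F2 with F4 (Pd2(dba)3 as a source of zerovalent palladium, AsPh3, CuI, DMF, rt) joins the chromone to the vinyl group and comes back to the route at 11.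

Step 5. CrCl2 or the chromium carbenoid may reduce or add in conjugate fashion to the electron-poor 3-formylpyranone, and the E selectivity may be incomplete. The fallback sets out from aldehyde 7: Knoevenagel–Doebner condensation with malonic acid in pyridine gives (E)-3-(7-isopropoxy-4-oxo-4H-chromen-3-yl)acrylic acid F5, and iododecarboxylation with N-iodosuccinimide and catalytic LiOAc in MeCN–H2O (catalytic Hunsdiecker reaction, aided by donation from O1 through C2=C3) comes back to the route at 9.

Step 10. Ruthenium hydride species may move the terminal double bond into conjugation with ring B, and the chelating 2'-hydroxy/4-oxo and guaiacol-type oxygens may sequester the catalyst, so conversion may stall. The fallback sets out from 16: acetylation (Ac2O, pyridine) gives 3'-allyl-2',4',7-triacetoxy-5'-methoxyisoflavone F6; cross-metathesis with 17 under the same catalyst gives 2',4',7-triacetoxy-5'-methoxy-3'-prenylisoflavone F7; mild methanolysis (K2CO3, MeOH, 0 °C) removes the acetates without acid and comes back to the route at 18.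

**Further compounds**
F1 | step 6 | (E)-2-(tributylstannyl)vinyllithium | [Li]/C=C/[Sn](CCCC)(CCCC)CCCC
F2 | step 6 | 2-allyl-4-hydroxy-3-isopropoxy-4-[(E)-2-(tributylstannyl)vinyl]cyclobut-2-en-1-one (racemic) | C=CCC1=C(OC(C)C)C(O)(/C=C/[Sn](CCCC)(CCCC)CCCC)C1=O
F3 | step 6 | (E)-3-(dimethylamino)-1-(2-hydroxy-4-isopropoxyphenyl)prop-2-en-1-one | CN(C)/C=C/C(=O)c1ccc(OC(C)C)cc1O
F4 | step 6 | 3-iodo-7-isopropoxy-4H-chromen-4-one | O=c1c(I)coc2cc(OC(C)C)ccc12
F5 | step 5 | (E)-3-(7-isopropoxy-4-oxo-4H-chromen-3-yl)acrylic acid | OC(=O)/C=C/c1coc2cc(OC(C)C)ccc2c1=O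
F6 | step 10 | 3'-allyl-2',4',7-triacetoxy-5'-methoxyisoflavone | COc1cc(-c2coc3cc(OC(C)=O)ccc3c2=O)c(OC(C)=O)c(CC=C)c1OC(C)=O
F7 | step 10 | 2',4',7-triacetoxy-5'-methoxy-3'-prenylisoflavone | COc1cc(-c2coc3cc(OC(C)=O)ccc3c2=O)c(OC(C)=O)c(CC=C(C)C)c1OC(C)=O
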